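The numbers were chosen freely; what happens was integrated by code.

Lump G, L and Z into one pool and follow its fraction of the charge; L.D forms from the L part of that pool.

- zeta: X 0.050 M; J 1.50 equiv; time 30 h
- gamma: X 0.050 M; J 1.50 equiv; time 60 h

    X + J → G + D (k1 = 0.042 L mol⁻¹ min⁻¹)
    G ⇌ L (K2 = 0.55, k2 = 0.016 min⁻¹)
    G ⇌ Z (K3 = 3.0, k3 = 0.0053 min⁻¹)
    L + D → L.D (k4 = 0.087 L mol⁻¹ min⁻¹)
    J → Q (k5 = 1.5 × 10⁻⁵ min⁻¹)

- which of these there is most of at the end, counted by the X in it, zeta (L.D / Z / L / G)
- which of these there is most of at the end, counted by the X in it, gamma (L.D / Z / L / G)
- how much there is at the end of the one of these that leads, in percent of the X charged: zeta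
- how much there is at the end of the one of these that leads, in percent of the X charged: gamma

1. First rung: G and L relax with a half-life of 0.256 h, then G and Z with 1.63 h, so the pool keeps close to a pre-equilibrium. The L share of the pool is then 0.121.

2. Next rung: X enters the pool. Taken as one charge, it arrives 8.72 h late, which is the mean stay of X with J at its 1.50 equiv.

3. Slow rung: each X converted gives one D and each L.D removes one, so D equals the pool. The drain is second-order in the pool, with D taken at 0.5 of the charge for the corrections.

4. Two corrections enter. The drain lowers L against G by 0.0748, and Z lags its release by 0.149, which moves the L share to 0.102. This gives 37.7 h, the drain time, in which the second-order drain halves a pool present from the start, and the lag is shorter than that.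

5. Last rung: J decays to Q with a half-life of 32 d, and my reckoning ignores it.

6. My reckoning for zeta: L.D stands at 36.1%. X keeps 5.60%, and Z holds 0.700 of the pool, so Z reaches 40.8% and leads, standing higher than L.D. For gamma, L.D stands at 57.6% against Z at 29.1%, so L.D leads, standing higher than Z.

7. The forecast names Z at 39% for zeta and L.D at 57% for gamma, on the ground that “That pool drains slowly and second-order into L.D because D matches the pool”.

8. The simulation gives Z at 40.5% for zeta, with L.D at 34.9%, and L.D at 56.4% for gamma, with Z at 29.4%. The forecast held on both leaders and both amounts.

9. Zeta and gamma differ in time, and that difference is the main reason for the gap in L.D, 56.4% in gamma against 34.9% in zeta. Counted in drain times, zeta has run 0.796 and gamma 1.59. The drain time carries to a neighbour of gamma charged with 0.12 M of X. With the share held, drain time and lag both scale inversely with the charge, to 15.7 h and 3.63 h, which reckons L.D at 78.2% after 60 h. That neighbour holds 77.1% as L.D.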